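The two identical 4-oxyquinolinone units flank one carbon of a p-menthane core, so the target is traced back to an achiral p-quinol and two molecules of 4-hydroxy-1-methylquinolin-2-one. The key step exploits the dimethylpyran ring: its O–C(CH3)2–CH unit is an isopropyl group on an O-bearing quaternary carbon in disguise. Acid ionises the tertiary C–O bond of a cis-fused dihydrofuran with angular isopropyl, a 1,2-hydride shift moves the cation to the isopropyl carbon and the enol oxygen re-closes, expanding the five-membered ring to the pyran while the second quinolinone bridges to a tertiary carbinol; two stereocentres are set under thermodynamic control.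

Key step: step 5

Remark: the sense of induction in step 2 is assumed to be selectable by using the quinine-derived squaramide or its quinidine-derived pseudo-enantiomer; the catalyst that gives (6bS,10aS)-7 is taken.

Step 1
Reactants: 1 4-(propan-2-yl)phenol
Product: 3 4-hydroxy-4-(propan-2-yl)cyclohexa-2,5-dien-1-one, via p-peroxyquinol 2 (not isolated)
Conditions: Oxone (2KHSO5·KHSO4·K2SO4), NaHCO3, MeCN/H2O, rt; then Me2S
Reagents that add atoms: Oxone, active component potassium peroxymonosulfate, [K+].[O-]S(=O)(=O)OO
Why: Oxidative dearomatisation: singlet oxygen released from buffered peroxymonosulfate should add to the para position of the phenol to give the p-peroxyquinol, which Me2S reduces to the p-quinol; no stereocentre is formed (C4 is prochiral).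

Step 2
Reactants: 3 4-hydroxy-4-(propan-2-yl)cyclohexa-2,5-dien-1-one; 4 4-hydroxy-1-methylquinolin-2(1H)-one
Product: 7 (6bS,10aS)-5-methyl-10a-(propan-2-yl)-6b,7-dihydro[1]benzofuro[3,2-c]quinoline-6,8(5H,10aH)-dione, via Michael adduct 5 (not isolated), via cyclic hemiketal 6 (not isolated)
Conditions: quinine-derived 3,5-bis(trifluoromethyl)phenyl squaramide (10 mol %), THF, −20 °C; then p-TsOH·H2O (20 mol %), 4 Å MS, 40 °C
Reagents that add atoms: none
Why: Desymmetrising Michael addition under bifunctional hydrogen-bond-donor/tertiary-amine catalysis (the ion-paired enolate of 4 should add to one enantiotopic enone syn to the hydroxyl, which fixes both stereocentres), followed by acid-catalysed hemiketalisation–dehydration of the vinylogous acid (furan annulation), which is possible only for the syn adduct and makes the reversible addition productive.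

Step 3
Reactants: 7 (6bS,10aS)-5-methyl-10a-(propan-2-yl)-6b,7-dihydro[1]benzofuro[3,2-c]quinoline-6,8(5H,10aH)-dione; 4 4-hydroxy-1-methylquinolin-2(1H)-one
Product: 8 (6bS,10S,10aS)-10-(4-hydroxy-1-methyl-2-oxo-1,2-dihydroquinolin-3-yl)-5-methyl-10a-(propan-2-yl)-6b,7,9,10-tetrahydro[1]benzofuro[3,2-c]quinoline-6,8(5H,10aH)-dione
Conditions: 4 (1.2 equiv), the same squaramide catalyst (10 mol %), THF, 40 °C
Reagents that add atoms: none
Why: Michael addition of the cyclic 1,3-dicarbonyl to the γ,γ-disubstituted enone: axial attack anti to the pseudo-axial ring C–O bond (reinforced by the catalyst, matched case) should place the new quinolinone trans to the ring oxygen and so trans to the first quinolinone, and the adduct is drawn off as the bridged hemiketal that only this axial isomer can form.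

Step 4
Reactants: 8 (6bS,10S,10aS)-10-(4-hydroxy-1-methyl-2-oxo-1,2-dihydroquinolin-3-yl)-5-methyl-10a-(propan-2-yl)-6b,7,9,10-tetrahydro[1]benzofuro[3,2-c]quinoline-6,8(5H,10aH)-dione
Product: 9 (6bS,10S,10aS)-8-hydroxy-10-(4-hydroxy-1-methyl-2-oxo-1,2-dihydroquinolin-3-yl)-5,8-dimethyl-10a-(propan-2-yl)-6b,7,8,9,10,10a-hexahydro[1]benzofuro[3,2-c]quinolin-6(5H)-one (epimers at C8)
Conditions: MeMgBr (4 equiv), CeCl3, THF, −78 to 0 °C; aq NH4Cl
Reagents that add atoms: methylmagnesium bromide, C[Mg]Br
Why: Cerium-modified Grignard 1,2-addition to the hindered, enolisable ketone after deprotonation of the acidic enol (the quinolinone lactams are inert); the configuration of the new carbinol is irrelevant because this carbon is ionised in step 5.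

Step 5
Reactants: 9 (6bS,10S,10aS)-8-hydroxy-10-(4-hydroxy-1-methyl-2-oxo-1,2-dihydroquinolin-3-yl)-5,8-dimethyl-10a-(propan-2-yl)-6b,7,8,9,10,10a-hexahydro[1]benzofuro[3,2-c]quinolin-6(5H)-one (epimers at C8)
Product: 11 target dimer (configuration as in the compound list), via bridged ether 10 (not isolated)
Conditions: p-TsOH·H2O (0.3 equiv), toluene, 80 °C
Reagents that add atoms: none
Why: Proposed new method: p-TsOH should first ionise the tertiary alcohol, the cation being trapped by the axial quinolinone enol (bridged ether 10); protonation of the vinylogous carbamate then ionises the crowded tertiary alkyl C–O bond of the dihydrofuran, a 1,2-hydride shift from the isopropyl methine (entering on the face the oxygen has left) gives the 2-propyl cation, and the freed enol oxygen closes on it. The closest known reactions are the acid-catalysed cyclisations of cannabidiol-type terpenyl enols to tetrahydrocannabinol and iso-tetrahydrocannabinol ethers, tert-alkyl ester and ether ionisation, and the acid interconversion of tertiary terpene ethers through 1,2-hydride shifts; the sequence C–O ionisation/hydride shift/re-closure has not been shown for dihydrofuroquinolinones. Both rings close by collapse of an enol oxygen on a tertiary carbocation (SN1 etherification): ring B as a six-membered 1,3-diaxial bridge, the pyran ring as a six-membered ring in place of the five-membered one (net one-carbon ring expansion). The O-bearing quaternary carbon is set by the tether (only the face syn to the axial quinolinone can be reached), and the ring-fusion CH by the hydride entering anti to the isopropyl carbon, which becomes equatorial; this is also the thermodynamic outcome (trans-fused, both ring bonds equatorial) and can be reached by equilibration because ionisation and hydride shift are reversible. The step needs the hydride to come from the isopropyl group and not from the quinolinone-bearing methines: the bridge formed first makes one of them a bridgehead that cannot planarise, which holds the absolute configuration, while the other, should it epimerise through its quinolinone-stabilised cation, can only return equatorial and trans in the locked chair; relief of strain at the fully substituted ether carbon drives the five-to-six change.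

Compound list
1 | 4-(propan-2-yl)phenol | CC(C)c1ccc(O)cc1 | starting material
2 | 4-hydroperoxy-4-(propan-2-yl)cyclohexa-2,5-dien-1-one (p-peroxyquinol, not isolated) | CC(C)C1(OO)C=CC(=O)C=C1 | intermediate
3 | 4-hydroxy-4-(propan-2-yl)cyclohexa-2,5-dien-1-one (p-quinol, achiral) | CC(C)C1(O)C=CC(=O)C=C1 | intermediate
4 | 4-hydroxy-1-methylquinolin-2(1H)-one | Cn1c(=O)cc(O)c2ccccc21 | starting material
5 | 4-hydroxy-3-[(1S,2S)-2-hydroxy-5-oxo-2-(propan-2-yl)cyclohex-3-en-1-yl]-1-methylquinolin-2(1H)-one (Michael adduct, quinolinone syn to OH, not isolated) | Cn1c(=O)c(c(O)c2ccccc21)[C@@H]1CC(=O)C=C[C@@]1(O)C(C)C | intermediate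
6 | (6bS,10aS)-11a-hydroxy-5-methyl-10a-(propan-2-yl)-6a,6b,7,11a-tetrahydro[1]benzofuro[3,2-c]quinoline-6,8(5H,10aH)-dione (cyclic hemiketal, C6a and C11a not defined, not isolated) | CN1C(=O)C2[C@@H]3CC(=O)C=C[C@]3(C(C)C)OC2(O)c2ccccc12 | intermediate
7 | (6bS,10aS)-5-methyl-10a-(propan-2-yl)-6b,7-dihydro[1]benzofuro[3,2-c]quinoline-6,8(5H,10aH)-dione (cis-fused dihydrofuran enone) | Cn1c(=O)c2c(c3ccccc31)O[C@@]1(C(C)C)C=CC(=O)C[C@H]12 | intermediate
8 | (6bS,10S,10aS)-10-(4-hydroxy-1-methyl-2-oxo-1,2-dihydroquinolin-3-yl)-5-methyl-10a-(propan-2-yl)-6b,7,9,10-tetrahydro[1]benzofuro[3,2-c]quinoline-6,8(5H,10aH)-dione (second quinolinone trans to the ring oxygen) | Cn1c(=O)c2c(c3ccccc31)O[C@@]1(C(C)C)[C@H](c3c(O)c4ccccc4n(C)c3=O)CC(=O)C[C@H]12 | intermediate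
9 | (6bS,10S,10aS)-8-hydroxy-10-(4-hydroxy-1-methyl-2-oxo-1,2-dihydroquinolin-3-yl)-5,8-dimethyl-10a-(propan-2-yl)-6b,7,8,9,10,10a-hexahydro[1]benzofuro[3,2-c]quinolin-6(5H)-one (epimers at C8) | Cn1c(=O)c2c(c3ccccc31)O[C@@]1(C(C)C)[C@H](c3c(O)c4ccccc4n(C)c3=O)CC(C)(O)C[C@H]12 | intermediate
10 | bridged ether: 9 minus water, the 4-oxygen of the pendant quinolinone bonded to C8 on the face syn to that quinolinone (ring B closed), cis-fused dihydrofuran and angular isopropyl retained (not isolated) | Cn1c(=O)c2c(c3ccccc31)O[C@]3(C(C)C)[C@H]2C[C@]2(C)C[C@H]3c1c(c3ccccc3n(C)c1=O)O2 | intermediate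
11 | target dimer: cyclohexane carrying a trans-fused 2,2-dimethyl-3,4-dihydropyrano[3,2-c]quinolin-5-one (ring A) and a bridging 2-methylpyrano[3,2-c]quinolin-5-one (ring B) that is cis to the CMe2 carbon and trans to the ring A quinolinone | Cn1c(=O)c2c(c3ccccc31)OC(C)(C)[C@H]1[C@H]2C[C@]2(C)C[C@H]1c1c(c3ccccc3n(C)c1=O)O2 | target

Total step count: 5. Longest linear sequence: 5 steps (from 1).

Steps most likely to fail

1. Step 5. The cation next to the quinolinone-bearing methines may lose a proton or take a hydride from the ring instead of from the isopropyl group, or the ether may re-close five-membered faster than the hydride shift, so that the cation manifold does not funnel cleanly and configuration erodes. Fallback with known chemistry, setting out from 4 and coming back at 11: 4 is condensed with 3-methylbut-2-enal (pyridine, 110 °C; Knoevenagel condensation/oxa-6π electrocyclisation) to N-methylflindersine F1. Thermolysis of F1 (Ph2O, about 200 °C) opens the 2H-pyran and, after a [1,7]-hydrogen shift, should give diene F2. F2 dimerises by Diels–Alder reaction (one molecule as diene, the E-configured styrene-type double bond of the second as dienophile, vinyl group endo) to bis-enol F3. Markovnikov hydroalkoxylation of both alkenes of F3 (in the melt, completed with p-TsOH) should give racemic 11, here by direct closure of the pyran ring. Chromatography and preparative chiral SFC then deliver 11 and its enantiomer F4.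

2. Step 2. Retro-Michael equilibration and diversion into a bridged oxa-Michael adduct may erode enantiofacial control before the slow etherification of the tertiary alcohol. Fallback setting out from 3 and coming back at 8: chiral phosphoric acid-catalysed acetalisation/oxa-Michael desymmetrisation of 3 with acetaldehyde gives the cis-fused dioxolane enone F5 (a temporary ring). Michael addition of 4 (Et3N, MeCN) to the remaining enone, trans to the ring oxygen, gives Michael adduct F6. DBU then induces retro-oxa-Michael opening with loss of acetaldehyde to hydroxy enone F7. A second, hydroxyl-directed Michael addition of 4 followed by p-TsOH-mediated cyclodehydration should give 8 directly.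

3. Step 3. Addition at the neopentyl-type β-carbon may be slow, with retro-Michael equilibration and insufficient facial control. Fallback setting out from 7 and coming back at 11: 1,2-addition of MeMgBr/CeCl3 to enone 7 gives tertiary allylic alcohol F8. BF3·OEt2-mediated Friedel–Crafts-type allylic alkylation of 4 (CH2Cl2, 0 °C; the reaction type used to couple p-menthadienol with resorcinols) at the secondary allyl terminus gives allylated alkene F9. F9 under the conditions of step 5 should then give 11, the reversible alkylation being funnelled through the bridging closure that only the trans isomer can undergo.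

Further compounds
F1 | step 5 | N-methylflindersine (2,2,6-trimethyl-2H-pyrano[3,2-c]quinolin-5(6H)-one) | Cn1c(=O)c2C=CC(C)(C)Oc2c2ccccc21
F2 | step 5 | 4-hydroxy-1-methyl-3-[(1E)-3-methylbuta-1,3-dien-1-yl]quinolin-2(1H)-one | Cn1c(=O)c(/C=C/C(C)=C)c(O)c2ccccc21
F3 | step 5 | 3,3'-[5-methyl-2-(prop-1-en-2-yl)cyclohex-4-ene-1,3-diyl]bis(4-hydroxy-1-methylquinolin-2(1H)-one), racemic, 1,2-trans-2,3-cis (the enantiomer leading to 11 is drawn) | CC(=C)[C@H]1[C@H](c2c(O)c3ccccc3n(C)c2=O)CC(C)=C[C@H]1c1c(O)c2ccccc2n(C)c1=O
F4 | step 5 | enantiomer of 11 | Cn1c(=O)c2c(c3ccccc31)OC(C)(C)[C@@H]1[C@@H]2C[C@@]2(C)C[C@@H]1c1c(c3ccccc3n(C)c1=O)O2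
F5 | step 2 | cis-fused 2-methyl-7a-(propan-2-yl)-3a,4-dihydro-1,3-benzodioxol-5(7aH)-one (acetal carbon not defined) | CC1O[C@@H]2CC(=O)C=C[C@]2(C(C)C)O1
F6 | step 2 | 7-(4-hydroxy-1-methyl-2-oxo-1,2-dihydroquinolin-3-yl)-2-methyl-7a-(propan-2-yl)hexahydro-1,3-benzodioxol-5-one (quinolinone trans to the ring oxygen at C7a) | CC1O[C@@H]2CC(=O)C[C@@H](c3c(O)c4ccccc4n(C)c3=O)[C@]2(C(C)C)O1
F7 | step 2 | 4-hydroxy-3-[6-hydroxy-3-oxo-6-(propan-2-yl)cyclohex-4-en-1-yl]-1-methylquinolin-2(1H)-one (quinolinone trans to OH) | CC(C)[C@@]1(O)C=CC(=O)C[C@H]1c1c(O)c2ccccc2n(C)c1=O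
F8 | step 3 | (6bS,10aS)-8-hydroxy-5,8-dimethyl-10a-(propan-2-yl)-6b,7,8,10a-tetrahydro[1]benzofuro[3,2-c]quinolin-6(5H)-one (epimers at C8) | Cn1c(=O)c2c(c3ccccc31)O[C@@]1(C(C)C)C=CC(C)(O)C[C@H]12
F9 | step 3 | 10-(4-hydroxy-1-methyl-2-oxo-1,2-dihydroquinolin-3-yl)-5,8-dimethyl-10a-(propan-2-yl)-6b,7,10,10a-tetrahydro[1]benzofuro[3,2-c]quinolin-6(5H)-one (configuration as in 8) | Cn1c(=O)c2c(c3ccccc31)O[C@@]1(C(C)C)[C@H](c3c(O)c4ccccc4n(C)c3=O)C=C(C)C[C@H]12
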